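**Plan**

1. Locants: terpenoid chain C1 (ArCH2) to C15 (CMe2–O); the cyclohexene ring is C2–C7. Retrosynthetic cuts, in order: C1–C2 (benzyl–alkenyl bond, opens the macrolide), the tertiary ester C15–O, C9–C10, then C3–C4 of the ring, then C7–CH3 (retro-semipinacol).
2. Forward: an acyclic (E)-allylic tertiary alcohol is brominated with a 1,2-methyl shift to a β-bromo methyl ketone (C6–Br next to quaternary C7). The ring is then closed between C3 and C4 by alkylation of the methyl ketone enolate, with C-methylation in the same flask.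
3. Feature that allows this closure: in ring C2–C7, C2 lies between the all-carbon quaternary C7 and C3, so as a ketone it can enolise only toward C3, and the primary carbon C4 is reached in a 6-exo ring. The same ketone then gives the tetrasubstituted C2=C3 enol triflate.
4. Chain and macrocycle: Negishi coupling C9–C10 with a C10–C15 alkenyl iodide, bromide opening of the terminal epoxide, acylation of the tertiary alcohol, epoxidation of C10=C11, then closure of the 16-membered ring at C1–C2 by an intramolecular benzylzinc/alkenyl triflate Negishi coupling.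
5. Stereochemistry: C6/C7 from the E alkene geometry (anti addition of Br and CH3) plus a cinchona catalyst; C14 from a Shi epoxide opened with inversion by bromide; C10/C11 from Shi epoxidation of the E alkene.

Key step: step 6

Remark: for the catalyst in step 4, whichever member of the quinidine/quinine pseudoenantiomeric pair delivers bromine to the face that leads to (3S,4S)-6 is the one to be used. Compounds 1, 2, 13 and 19 are taken as catalogue materials.

**Route**

Step 1
Reactants: 1 3-(triphenyl-λ5-phosphanylidene)oxolan-2-one; 2 3-[(tert-butyldimethylsilyl)oxy]propanal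
Product: 3 (3E)-3-{3-[(tert-butyldimethylsilyl)oxy]propylidene}oxolan-2-one
Conditions: toluene, 25 → 60 °C
Reagents that add atoms: none
Why: Wittig olefination with an ester-stabilised ylide should give the (E)-alkylidene lactone (vinyl H syn to C=O), the geometry that later fixes the relative configuration at C6/C7.

Step 2
Reactants: 3 (3E)-3-{3-[(tert-butyldimethylsilyl)oxy]propylidene}oxolan-2-one
Product: 4 (3E)-3-{3-[(tert-butyldimethylsilyl)oxy]propylidene}-4-methylpentane-1,4-diol
Conditions: MeLi, CeCl3, THF, −78 °C; aq. NH4Cl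
Reagents that add atoms: methyllithium (C[Li])
Why: Double 1,2-addition of the organocerium reagent to the lactone carbonyl (ester to tertiary alcohol) should leave the alkene geometry and the silyl ether untouched and brings in the two methyl groups that become C3 and the C7 methyl.

Step 3
Reactants: 4 (3E)-3-{3-[(tert-butyldimethylsilyl)oxy]propylidene}-4-methylpentane-1,4-diol
Product: 5 (3E)-6-[(tert-butyldimethylsilyl)oxy]-3-{2-[(tert-butyldiphenylsilyl)oxy]ethyl}-2-methylhex-3-en-2-ol
Conditions: t-BuPh2SiCl, imidazole, CH2Cl2, 0 °C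
Reagents that add atoms: tert-butyl(chloro)diphenylsilane (CC(C)(C)[Si](Cl)(c1ccccc1)c1ccccc1)
Why: Silylation with the bulky chlorosilane is selective for the primary over the tertiary hydroxyl and masks the C9 oxygen as a non-participating group for step 4.

Step 4
Reactants: 5 (3E)-6-[(tert-butyldimethylsilyl)oxy]-3-{2-[(tert-butyldiphenylsilyl)oxy]ethyl}-2-methylhex-3-en-2-ol
Product: 6 (3S,4S)-4-bromo-6-[(tert-butyldimethylsilyl)oxy]-3-{2-[(tert-butyldiphenylsilyl)oxy]ethyl}-3-methylhexan-2-one
Conditions: N-bromosuccinimide, hydroquinidine or hydroquinine 1,4-phthalazinediyl diether (10 mol %, the pseudoenantiomer that delivers (3S,4S)-6), N-Boc-phenylglycine (10 mol %, matched enantiomer), toluene, −40 °C, dark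
Reagents that add atoms: N-bromosuccinimide (O=C1CCC(=O)N1Br)
Why: Catalytic enantioselective bromination/semipinacol rearrangement, in which bromine is delivered to one alkene face at C6 and a methyl group migrates from the carbinol carbon to C7 anti to bromine, so the E geometry gives the like (3S,4S) relation and the catalyst sets the absolute sense.

Step 5
Reactants: 6 (3S,4S)-4-bromo-6-[(tert-butyldimethylsilyl)oxy]-3-{2-[(tert-butyldiphenylsilyl)oxy]ethyl}-3-methylhexan-2-one
Product: 7 (3S,4S)-4,6-dibromo-3-{2-[(tert-butyldiphenylsilyl)oxy]ethyl}-3-methylhexan-2-one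
Conditions: Ph3PBr2, CH2Cl2, 0 → 25 °C
Reagents that add atoms: dibromotriphenylphosphorane (BrP(Br)(c1ccccc1)(c1ccccc1)c1ccccc1)
Why: Direct bromodesilylation of the primary tert-butyldimethylsilyl ether (Appel-type oxyphosphonium displacement) should spare the bulkier tert-butyldiphenylsilyl ether and the ketone and gives the primary bromide at C4.

Step 6
Reactants: 7 (3S,4S)-4,6-dibromo-3-{2-[(tert-butyldiphenylsilyl)oxy]ethyl}-3-methylhexan-2-one
Product: 9 (2S,3S)-3-bromo-2-{2-[(tert-butyldiphenylsilyl)oxy]ethyl}-2,6-dimethylcyclohexan-1-one (both C6 epimers), via cyclohexanone 8 (not isolated)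
Conditions: KN(SiMe3)2 (1.05 equiv), THF, −78 → 0 °C; then KN(SiMe3)2 (1.1 equiv), −78 °C; MeI (1.05 equiv), −78 → −20 °C
Reagents that add atoms: iodomethane (CI)
Why: KN(SiMe3)2 removes a proton from the acetyl CH3 of 7, the only enolisable position because the other α-carbon (C7) is quaternary, and the potassium enolate displaces the primary bromide at C4 by SN2, the closest known type being the intramolecular alkylation of a ketone enolate (cycloalkylation). The six-membered ring closes in the 6-exo-tet mode through carbon; O-alkylation would need a seven-membered enol ether and attack at the secondary neopentyl C6 bromide a four-membered ring, so neither should compete. A second equivalent of base enolises cyclohexanone 8, again toward C3 only, and MeI adds the methyl group, so both carbon substituents of the future alkene carbon C3 are in place after one operation. No lasting stereocentre is formed: C3 becomes a mixture of epimers that step 7 erases, while C6 and C7 are untouched because C7 has no hydrogen and no acidic hydrogen lies between the carbonyl and the C6–Br bond. The selectivity needed is C- over O-alkylation and mono- over dimethylation, which the potassium enolate in THF at low temperature, one equivalent of MeI and the hindered, less acidic α-methine of 9 should secure.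

Step 7
Reactants: 9 (2S,3S)-3-bromo-2-{2-[(tert-butyldiphenylsilyl)oxy]ethyl}-2,6-dimethylcyclohexan-1-one (both C6 epimers)
Product: 10 (5S,6S)-5-bromo-6-{2-[(tert-butyldiphenylsilyl)oxy]ethyl}-2,6-dimethylcyclohex-1-en-1-yl trifluoromethanesulfonate
Conditions: KN(SiMe3)2, THF, −78 → 0 °C; PhNTf2, −78 → 0 °C
Reagents that add atoms: N-phenylbis(trifluoromethanesulfonimide) (O=S(=O)(N(c1ccccc1)S(=O)(=O)C(F)(F)F)C(F)(F)F)
Why: O-Triflation of the only possible, tetrasubstituted enolate (enol triflate formation, as known for 2,2,6-trisubstituted cyclohexanones) removes the C3 stereocentre and sets the C2=C3 double bond.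

Step 8
Reactants: 10 (5S,6S)-5-bromo-6-{2-[(tert-butyldiphenylsilyl)oxy]ethyl}-2,6-dimethylcyclohex-1-en-1-yl trifluoromethanesulfonate
Product: 11 (5S,6S)-5-bromo-6-(2-hydroxyethyl)-2,6-dimethylcyclohex-1-en-1-yl trifluoromethanesulfonate
Conditions: HF·pyridine, pyridine, THF, 0 → 25 °C
Reagents that add atoms: none
Why: Fluoride-mediated desilylation under buffered conditions should free the primary alcohol without touching the alkenyl triflate or the secondary bromide.

Step 9
Reactants: 11 (5S,6S)-5-bromo-6-(2-hydroxyethyl)-2,6-dimethylcyclohex-1-en-1-yl trifluoromethanesulfonate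
Product: 12 (5S,6S)-5-bromo-6-(2-iodoethyl)-2,6-dimethylcyclohex-1-en-1-yl trifluoromethanesulfonate
Conditions: I2, PPh3, imidazole, CH2Cl2, 0 °C
Reagents that add atoms: iodine (II)
Why: Appel-type iodination converts the unhindered primary alcohol to the iodide by SN2 displacement of the oxyphosphonium group.

Step 10
Reactants: 13 6-methylhept-5-en-2-one
Product: 15 6-methylhept-5-en-1-yne, via enol phosphate 14 (not isolated)
Conditions: LiN(i-Pr)2, THF, −78 °C; ClP(O)(OEt)2; then LiN(i-Pr)2 (2.2 equiv), −78 → 25 °C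
Reagents that add atoms: none
Why: Kinetic enolisation at the methyl group, O-phosphorylation and base-induced elimination of the terminal enol phosphate give the terminal alkyne (one-pot methyl ketone to alkyne conversion).

Step 11
Reactants: 15 6-methylhept-5-en-1-yne
Product: 17 (1E)-1-iodo-2,6-dimethylhepta-1,5-diene, via alkenylalane 16 (not isolated)
Conditions: Me3Al, Cp2ZrCl2 (25 mol %), CH2Cl2, 0 → 25 °C; then I2, THF, −30 → 0 °C
Reagents that add atoms: trimethylaluminium (C[Al](C)C); iodine (II)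
Why: Zirconium-catalysed syn carboalumination (Negishi carboalumination) places CH3 on the inner and Al on the terminal alkyne carbon, and iodinolysis with retention gives the (E)-iodoalkene with the geometry of the later C10=C11 bond.

Step 12
Reactants: 17 (1E)-1-iodo-2,6-dimethylhepta-1,5-diene
Product: 18 (3S)-3-[(3E)-4-iodo-3-methylbut-3-en-1-yl]-2,2-dimethyloxirane
Conditions: 1,2:4,5-di-O-isopropylidene-β-L-erythro-2,3-hexodiulo-2,6-pyranose (30 mol %), KHSO5 (as 2KHSO5·KHSO4·K2SO4), K2CO3, Bu4NHSO4, MeCN–CH2(OMe)2–aq. Na2B4O7 buffer, 0 °C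
Reagents that add atoms: potassium peroxymonosulfate ([K+].[O-]S(=O)(=O)OO)
Why: Shi epoxidation, in which the dioxirane of the L-fructose-derived ketone attacks the electron-rich trisubstituted alkene through a spiro transition state on the face that gives the (S)-epoxide, while the iodoalkene is too electron-poor to react.

Step 13
Reactants: 19 3-formyl-4-hydroxybenzoic acid
Product: 21 3-formyl-4-[(triisopropylsilyl)oxy]benzoic acid, via silyl ester 20 (not isolated)
Conditions: i-Pr3SiCl (2.2 equiv), imidazole, DMF, 25 °C; then THF–H2O–AcOH, 25 °C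
Reagents that add atoms: chlorotri(propan-2-yl)silane (CC(C)[Si](Cl)(C(C)C)C(C)C)
Why: Silylation of both phenol and acid followed by selective hydrolysis of the labile silyl ester leaves the phenol as a robust aryl silyl ether.

Step 14
Reactants: 21 3-formyl-4-[(triisopropylsilyl)oxy]benzoic acid
Product: 22 3-(hydroxymethyl)-4-[(triisopropylsilyl)oxy]benzoic acid
Conditions: NaBH4, THF–MeOH, −20 → 0 °C
Reagents that add atoms: none
Why: Chemoselective borohydride reduction of the aldehyde in the presence of the carboxylate gives the benzylic alcohol, the bulky silyl group disfavouring O-to-O silyl migration.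

Step 15
Reactants: 22 3-(hydroxymethyl)-4-[(triisopropylsilyl)oxy]benzoic acid
Product: 23 3-(chloromethyl)-4-[(triisopropylsilyl)oxy]benzoyl chloride
Conditions: SOCl2, DMF (cat.), CH2Cl2, 0 → 25 °C; evaporation
Reagents that add atoms: thionyl chloride (O=S(Cl)Cl)
Why: Vilsmeier-type activation with SOCl2/DMF converts the benzylic alcohol to the chloride and the acid to the acyl chloride in one operation.

Step 16
Reactants: 12 (5S,6S)-5-bromo-6-(2-iodoethyl)-2,6-dimethylcyclohex-1-en-1-yl trifluoromethanesulfonate; 18 (3S)-3-[(3E)-4-iodo-3-methylbut-3-en-1-yl]-2,2-dimethyloxirane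
Product: 25 (5S,6S)-5-bromo-6-{(3E)-6-[(2S)-3,3-dimethyloxiran-2-yl]-4-methylhex-3-en-1-yl}-2,6-dimethylcyclohex-1-en-1-yl trifluoromethanesulfonate, via alkylzinc iodide 24 (not isolated)
Conditions: Zn dust (Me3SiCl/BrCH2CH2Br-activated), THF, 30 °C; then 18, Pd(dppf)Cl2 (5 mol %), THF, 25 °C
Reagents that add atoms: none
Why: Zinc inserts only into the primary C–I bond, and the Negishi coupling of the alkylzinc with the alkenyl iodide keeps the E geometry because the iodide undergoes oxidative addition far faster than the hindered alkenyl triflate.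

Step 17
Reactants: 25 (5S,6S)-5-bromo-6-{(3E)-6-[(2S)-3,3-dimethyloxiran-2-yl]-4-methylhex-3-en-1-yl}-2,6-dimethylcyclohex-1-en-1-yl trifluoromethanesulfonate
Product: 26 (5S,6S)-5-bromo-6-[(3E,7R)-7-bromo-8-hydroxy-4,8-dimethylnon-3-en-1-yl]-2,6-dimethylcyclohex-1-en-1-yl trifluoromethanesulfonate
Conditions: Li2NiBr4, THF, 0 → 25 °C; pH 7 phosphate buffer
Reagents that add atoms: dilithium tetrabromonickelate ([Li+].[Li+].[Ni+2].[Br-].[Br-].[Br-].[Br-])
Why: Bromide opens the epoxide by SN2 at the less substituted carbon C14 with inversion, which turns the (S)-epoxide into the (R)-bromide and frees the tertiary alcohol.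

Step 18
Reactants: 26 (5S,6S)-5-bromo-6-[(3E,7R)-7-bromo-8-hydroxy-4,8-dimethylnon-3-en-1-yl]-2,6-dimethylcyclohex-1-en-1-yl trifluoromethanesulfonate; 23 3-(chloromethyl)-4-[(triisopropylsilyl)oxy]benzoyl chloride
Product: 27 (3R,6E)-3-bromo-9-[(1S,6S)-6-bromo-1,3-dimethyl-2-{[(trifluoromethyl)sulfonyl]oxy}cyclohex-2-en-1-yl]-2,6-dimethylnon-6-en-2-yl 3-(chloromethyl)-4-[(triisopropylsilyl)oxy]benzoate
Conditions: 23 (2 equiv), 4-(dimethylamino)pyridine (2.5 equiv), CH2Cl2, 0 → 35 °C
Reagents that add atoms: none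
Why: Acyl transfer through the N-acylpyridinium salt (nucleophilic catalysis) esterifies the tertiary alcohol without forming its alkoxide, so the bromohydrin should not close back to an epoxide.

Step 19
Reactants: 27 (3R,6E)-3-bromo-9-[(1S,6S)-6-bromo-1,3-dimethyl-2-{[(trifluoromethyl)sulfonyl]oxy}cyclohex-2-en-1-yl]-2,6-dimethylnon-6-en-2-yl 3-(chloromethyl)-4-[(triisopropylsilyl)oxy]benzoate
Product: 28 (3R)-3-bromo-5-[(2S,3S)-3-{2-[(1S,6S)-6-bromo-1,3-dimethyl-2-{[(trifluoromethyl)sulfonyl]oxy}cyclohex-2-en-1-yl]ethyl}-2-methyloxiran-2-yl]-2-methylpentan-2-yl 3-(chloromethyl)-4-[(triisopropylsilyl)oxy]benzoate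
Conditions: 1,2:4,5-di-O-isopropylidene-β-L-erythro-2,3-hexodiulo-2,6-pyranose (50 mol %), KHSO5 (as 2KHSO5·KHSO4·K2SO4), K2CO3, Bu4NHSO4, MeCN–CH2(OMe)2–aq. Na2B4O7 buffer, 0 °C
Reagents that add atoms: potassium peroxymonosulfate ([K+].[O-]S(=O)(=O)OO)
Why: Shi epoxidation of the only electron-rich alkene (the alkenyl triflate is deactivated) on the face set by the L-fructose-derived ketone gives the (10S,11S)-epoxide from the E alkene.

Step 20
Reactants: 28 (3R)-3-bromo-5-[(2S,3S)-3-{2-[(1S,6S)-6-bromo-1,3-dimethyl-2-{[(trifluoromethyl)sulfonyl]oxy}cyclohex-2-en-1-yl]ethyl}-2-methyloxiran-2-yl]-2-methylpentan-2-yl 3-(chloromethyl)-4-[(triisopropylsilyl)oxy]benzoate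
Product: 30 O-triisopropylsilyl ether of the target macrolide (6S,7S,10S,11S,14R), via benzylzinc chloride 29 (not isolated)
Conditions: Zn dust, LiCl, THF, 25 °C; then syringe-pump addition to Pd(OAc)2 (10 mol %), 2-dicyclohexylphosphino-2',6'-dimethoxybiphenyl (20 mol %), THF, 50 °C, final 1 mM
Reagents that add atoms: none
Why: Zinc inserts into the benzylic C–Cl bond and the intramolecular Negishi coupling with the alkenyl triflate, run by slow addition to the catalyst, closes the 16-membered ring at C1–C2 and creates the tetrasubstituted alkene without touching a stereocentre.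

Step 21
Reactants: 30 O-triisopropylsilyl ether of the target macrolide (6S,7S,10S,11S,14R)
Product: 31 target macrolide CNP0420597.1 (6S,7S,10S,11S,14R)
Conditions: Bu4NF, AcOH, THF, 0 °C
Reagents that add atoms: none
Why: Buffered fluoride cleavage of the aryl silyl ether (desilylation) frees the phenol under conditions that the epoxide, the tertiary ester and the secondary bromides should survive.

**Compound list**

1 | 3-(triphenyl-λ5-phosphanylidene)oxolan-2-one | O=C1OCCC1=P(c2ccccc2)(c2ccccc2)c2ccccc2 | starting material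
2 | 3-[(tert-butyldimethylsilyl)oxy]propanal | O=CCCO[Si](C)(C)C(C)(C)C | starting material
3 | (3E)-3-{3-[(tert-butyldimethylsilyl)oxy]propylidene}oxolan-2-one | O=C1OCC\C1=C/CCO[Si](C)(C)C(C)(C)C | intermediate
4 | (3E)-3-{3-[(tert-butyldimethylsilyl)oxy]propylidene}-4-methylpentane-1,4-diol | CC(C)(O)/C(CCO)=C/CCO[Si](C)(C)C(C)(C)C | intermediate
5 | (3E)-6-[(tert-butyldimethylsilyl)oxy]-3-{2-[(tert-butyldiphenylsilyl)oxy]ethyl}-2-methylhex-3-en-2-ol | CC(C)(O)/C(CCO[Si](c1ccccc1)(c1ccccc1)C(C)(C)C)=C/CCO[Si](C)(C)C(C)(C)C | intermediate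
6 | (3S,4S)-4-bromo-6-[(tert-butyldimethylsilyl)oxy]-3-{2-[(tert-butyldiphenylsilyl)oxy]ethyl}-3-methylhexan-2-one | CC(=O)[C@](C)(CCO[Si](c1ccccc1)(c1ccccc1)C(C)(C)C)[C@@H](Br)CCO[Si](C)(C)C(C)(C)C | intermediate
7 | (3S,4S)-4,6-dibromo-3-{2-[(tert-butyldiphenylsilyl)oxy]ethyl}-3-methylhexan-2-one | CC(=O)[C@](C)(CCO[Si](c1ccccc1)(c1ccccc1)C(C)(C)C)[C@@H](Br)CCBr | intermediate
8 | (2S,3S)-3-bromo-2-{2-[(tert-butyldiphenylsilyl)oxy]ethyl}-2-methylcyclohexan-1-one | O=C1[C@](C)(CCO[Si](c2ccccc2)(c2ccccc2)C(C)(C)C)[C@@H](Br)CCC1 | intermediate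
9 | (2S,3S)-3-bromo-2-{2-[(tert-butyldiphenylsilyl)oxy]ethyl}-2,6-dimethylcyclohexan-1-one (both C6 epimers) | O=C1[C@](C)(CCO[Si](c2ccccc2)(c2ccccc2)C(C)(C)C)[C@@H](Br)CCC1C | intermediate
10 | (5S,6S)-5-bromo-6-{2-[(tert-butyldiphenylsilyl)oxy]ethyl}-2,6-dimethylcyclohex-1-en-1-yl trifluoromethanesulfonate | CC1=C(OS(=O)(=O)C(F)(F)F)[C@](C)(CCO[Si](c2ccccc2)(c2ccccc2)C(C)(C)C)[C@@H](Br)CC1 | intermediate
11 | (5S,6S)-5-bromo-6-(2-hydroxyethyl)-2,6-dimethylcyclohex-1-en-1-yl trifluoromethanesulfonate | CC1=C(OS(=O)(=O)C(F)(F)F)[C@](C)(CCO)[C@@H](Br)CC1 | intermediate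
12 | (5S,6S)-5-bromo-6-(2-iodoethyl)-2,6-dimethylcyclohex-1-en-1-yl trifluoromethanesulfonate | CC1=C(OS(=O)(=O)C(F)(F)F)[C@](C)(CCI)[C@@H](Br)CC1 | intermediate
13 | 6-methylhept-5-en-2-one | CC(=O)CCC=C(C)C | starting material
14 | diethyl 6-methylhepta-1,5-dien-2-yl phosphate | C=C(OP(=O)(OCC)OCC)CCC=C(C)C | intermediate
15 | 6-methylhept-5-en-1-yne | C#CCCC=C(C)C | intermediate
16 | [(1E)-2,6-dimethylhepta-1,5-dien-1-yl]dimethylalumane | C[Al](C)/C=C(\C)CCC=C(C)C | intermediate
17 | (1E)-1-iodo-2,6-dimethylhepta-1,5-diene | I/C=C(\C)CCC=C(C)C | intermediate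
18 | (3S)-3-[(3E)-4-iodo-3-methylbut-3-en-1-yl]-2,2-dimethyloxirane | CC1(C)O[C@H]1CC/C(C)=C/I | intermediate
19 | 3-formyl-4-hydroxybenzoic acid | O=Cc1cc(C(=O)O)ccc1O | starting material
20 | triisopropylsilyl 3-formyl-4-[(triisopropylsilyl)oxy]benzoate | O=Cc1cc(C(=O)O[Si](C(C)C)(C(C)C)C(C)C)ccc1O[Si](C(C)C)(C(C)C)C(C)C | intermediate
21 | 3-formyl-4-[(triisopropylsilyl)oxy]benzoic acid | O=Cc1cc(C(=O)O)ccc1O[Si](C(C)C)(C(C)C)C(C)C | intermediate
22 | 3-(hydroxymethyl)-4-[(triisopropylsilyl)oxy]benzoic acid | OCc1cc(C(=O)O)ccc1O[Si](C(C)C)(C(C)C)C(C)C | intermediate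
23 | 3-(chloromethyl)-4-[(triisopropylsilyl)oxy]benzoyl chloride | ClCc1cc(C(Cl)=O)ccc1O[Si](C(C)C)(C(C)C)C(C)C | intermediate
24 | {2-[(1S,6S)-6-bromo-1,3-dimethyl-2-{[(trifluoromethyl)sulfonyl]oxy}cyclohex-2-en-1-yl]ethyl}(iodo)zinc | CC1=C(OS(=O)(=O)C(F)(F)F)[C@](C)(CC[Zn]I)[C@@H](Br)CC1 | intermediate
25 | (5S,6S)-5-bromo-6-{(3E)-6-[(2S)-3,3-dimethyloxiran-2-yl]-4-methylhex-3-en-1-yl}-2,6-dimethylcyclohex-1-en-1-yl trifluoromethanesulfonate | CC1=C(OS(=O)(=O)C(F)(F)F)[C@](C)(CC/C=C(\C)CC[C@@H]2OC2(C)C)[C@@H](Br)CC1 | intermediate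
26 | (5S,6S)-5-bromo-6-[(3E,7R)-7-bromo-8-hydroxy-4,8-dimethylnon-3-en-1-yl]-2,6-dimethylcyclohex-1-en-1-yl trifluoromethanesulfonate | CC1=C(OS(=O)(=O)C(F)(F)F)[C@](C)(CC/C=C(\C)CC[C@@H](Br)C(C)(C)O)[C@@H](Br)CC1 | intermediate
27 | (3R,6E)-3-bromo-9-[(1S,6S)-6-bromo-1,3-dimethyl-2-{[(trifluoromethyl)sulfonyl]oxy}cyclohex-2-en-1-yl]-2,6-dimethylnon-6-en-2-yl 3-(chloromethyl)-4-[(triisopropylsilyl)oxy]benzoate | CC1=C(OS(=O)(=O)C(F)(F)F)[C@](C)(CC/C=C(\C)CC[C@@H](Br)C(C)(C)OC(=O)c2ccc(O[Si](C(C)C)(C(C)C)C(C)C)c(CCl)c2)[C@@H](Br)CC1 | intermediate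
28 | (3R)-3-bromo-5-[(2S,3S)-3-{2-[(1S,6S)-6-bromo-1,3-dimethyl-2-{[(trifluoromethyl)sulfonyl]oxy}cyclohex-2-en-1-yl]ethyl}-2-methyloxiran-2-yl]-2-methylpentan-2-yl 3-(chloromethyl)-4-[(triisopropylsilyl)oxy]benzoate | CC1=C(OS(=O)(=O)C(F)(F)F)[C@](C)(CC[C@@H]2O[C@@]2(C)CC[C@@H](Br)C(C)(C)OC(=O)c3ccc(O[Si](C(C)C)(C(C)C)C(C)C)c(CCl)c3)[C@@H](Br)CC1 | intermediate
29 | benzylic zinc chloride of 28 (CH2ZnCl in place of CH2Cl) | CC1=C(OS(=O)(=O)C(F)(F)F)[C@](C)(CC[C@@H]2O[C@@]2(C)CC[C@@H](Br)C(C)(C)OC(=O)c3ccc(O[Si](C(C)C)(C(C)C)C(C)C)c(C[Zn]Cl)c3)[C@@H](Br)CC1 | intermediate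
30 | O-triisopropylsilyl ether of the target macrolide (6S,7S,10S,11S,14R) | CC1=C2Cc3cc(ccc3O[Si](C(C)C)(C(C)C)C(C)C)C(=O)OC(C)(C)[C@H](Br)CC[C@]3(C)O[C@H]3CC[C@]2(C)[C@@H](Br)CC1 | intermediate
31 | CNP0420597.1: 16-membered macrolide (6S,7S,10S,11S,14R) in which C3 of a 4-hydroxybenzoate is joined through CH2 (C1) to C2 of the 6-bromo-3,7-dimethylcyclohex-2-ene ring, C7 carries the chain with the C10/C11 epoxide and the C14 bromide, and the C15 tertiary oxygen closes the ester | CC1=C2Cc3cc(ccc3O)C(=O)OC(C)(C)[C@H](Br)CC[C@]3(C)O[C@H]3CC[C@]2(C)[C@@H](Br)CC1 | target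

**Count**

Total: 21 steps. Longest linear sequence: 15 steps (steps 1–9, then 16–21).

**Steps most likely to fail**

1. Step 20 (macrocyclising Negishi coupling). Coupling between molecules or protonation of the benzylic zinc reagent may outrun the slow closure of the 16-membered ring at the hindered alkenyl triflate, and zinc halide may open the epoxide while the reagent is being made. Fallback: starting from 28, the benzylic zinc chloride 29 is formed as before but quenched with Bu3SnCl to give the isolable, chromatographable benzylic stannane F1. A Stille macrocyclisation of F1 (Pd2(dba)3, AsPh3, LiCl, N-methylpyrrolidone, 60 °C, syringe-pump addition) then separates metalation from ring closure and rejoins the route at 30.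

2. Step 4 (asymmetric bromination/semipinacol rearrangement). Facial discrimination in bromine delivery may be poor on an acyclic alkene whose migrating group is an unactivated methyl, and bromoetherification may compete. Fallback: starting from 5, N-bromosuccinimide alone in CH2Cl2 at −20 °C gives the racemic bromoketone, that is 6 together with its (3R,4R)-enantiomer F2, since the anti shift fixes the relative configuration without a catalyst. The enantiomers are separated by preparative chromatography on a chiral stationary phase and the route continues from 6.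

3. Step 18 (acylation of the tertiary bromohydrin). Acyl transfer to the hindered tertiary hydroxyl may be so slow that alkylation of the pyridine by the benzylic chloride or loss of HBr takes over. Fallback: acid chloride 23 is converted to the symmetrical anhydride F3 (half an equivalent of water, pyridine, CH2Cl2). Alcohol 26 is then acylated with F3 under Lewis acid catalysis (Sc(OTf)3, MeCN, −20 °C), which rejoins the route at 27.

**Further compounds**

F1 | step 20 | (3R)-3-bromo-5-[(2S,3S)-3-{2-[(1S,6S)-6-bromo-1,3-dimethyl-2-{[(trifluoromethyl)sulfonyl]oxy}cyclohex-2-en-1-yl]ethyl}-2-methyloxiran-2-yl]-2-methylpentan-2-yl 3-[(tributylstannyl)methyl]-4-[(triisopropylsilyl)oxy]benzoate | CC1=C(OS(=O)(=O)C(F)(F)F)[C@](C)(CC[C@@H]2O[C@@]2(C)CC[C@@H](Br)C(C)(C)OC(=O)c3ccc(O[Si](C(C)C)(C(C)C)C(C)C)c(C[Sn](CCCC)(CCCC)CCCC)c3)[C@@H](Br)CC1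
F2 | step 4 | (3R,4R)-4-bromo-6-[(tert-butyldimethylsilyl)oxy]-3-{2-[(tert-butyldiphenylsilyl)oxy]ethyl}-3-methylhexan-2-one | CC(=O)[C@@](C)(CCO[Si](c1ccccc1)(c1ccccc1)C(C)(C)C)[C@H](Br)CCO[Si](C)(C)C(C)(C)C
F3 | step 18 | 3-(chloromethyl)-4-[(triisopropylsilyl)oxy]benzoic anhydride | O=C(OC(=O)c1ccc(O[Si](C(C)C)(C(C)C)C(C)C)c(CCl)c1)c1ccc(O[Si](C(C)C)(C(C)C)C(C)C)c(CCl)c1
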